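## Structural features

The target is an isoflavone. Benzene ring A is fused to the 4-pyranone ring C (a 4H-chromen-4-one) and carries hydroxyls at C5 and C7. The pentasubstituted benzene ring B is joined through C1' to C3 of ring C. Going round ring B from C1', there is OH on C2', a 3-hydroxy-3-methylbutyl chain on C3', OH on C4' and OMe on C5'; only C6' carries hydrogen. There is no stereocentre and no stereogenic double bond, so no stereochemical relationship has to be set. The fragile part is the tertiary alcohol, which sits two carbons from an arene carbon flanked by two phenols: protic or Lewis acid should turn it into a 2,2-dimethylchromane or an alkene. In addition, the polyphenol is easily oxidised, C2 of ring C is open to strong nucleophiles, and C2=C3 can be over-reduced. The real difficulty is ring B (a carbon substituent between two oxygens, next to a methoxy group that must stay distinct from the phenols) and a protection plan that can be removed without acid. The key step exploits that C3 carries ring B and is bonded to the C4 carbonyl, while C2 is a CH bonded to O1. An enamine of the ring B two-carbon unit therefore already holds C2 and C3, nucleophilic at C3 and, once acylated, electrophilic at C2. The ring A acyl partner has two equivalent ortho oxygens, so closure of ring C poses no regiochemical question.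

## Logic of the disconnections

20 from 19. No skeletal bond is cut. Two phenols of ring B are masked as benzyl ethers and the C1''–C2'' bond of the side chain is raised to a triple bond. All three changes are undone by one neutral hydrogenation, so the tertiary alcohol never meets acid next to free phenols. The gain is that the side chain becomes accessible by an sp–sp2 coupling. The forward step must spare C2=C3 of ring C.

19 from 13 and 16. The bonds C3–C4 and O1–C2 are cut, which opens ring C. The cut separates two benzene fragments of similar size. The ring A partner 16 is symmetrical and fully silylated, so ring A emerges with free 5-OH and 7-OH and needs no later deprotection. The forward step must acylate 13 at the aryl-bearing carbon and not at nitrogen or at the tertiary hydroxyl. It must then unmask the phenols and close the ring in the same flask, passing through 17 and 18.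

16 from 15, and 15 from 14. The C–Cl bond and four O–Si bonds are cut. The silyl groups mask the phenols, allow the acid chloride to be formed from the silyl ester without HCl, and leave by themselves in the key step. This gives 16 in two steps from 14. The demand is exhaustive silylation, including two chelated and crowded ortho hydroxyls, before 14 can decarboxylate.

13 from 8 and 11. The C=C bond of the enamine (the future C2=C3) is cut. This avoids the electron-rich arylacetaldehyde, which is prone to aldol reaction and oxidation, and avoids any acid hydrolysis. Reagent 11 brings the future C2 together with the amine and comes from 9, 10 and a one-carbon aldehyde (P–C and N–C bonds). The forward step is an olefination with a non-stabilised α-amino carbanion; it needs a potassium counter-ion for the elimination and must tolerate the free tertiary hydroxyl.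

8 from 6 and 7. The C3'–C(sp) bond is cut. The carbon between two oxygens cannot be alkylated cleanly by electrophilic substitution, whereas coupling of an iodide delivers all five side-chain carbons and the tertiary alcohol in one step. The coupling must work on a di-ortho-substituted iodide. Both phenols must be capped, otherwise an ortho-alkynylphenol would close to a benzofuran.

6 from 5, and 5 from 4. One O–benzyl bond and the C3'–I bond are cut. The free 2'-OH of 4 activates the only open ortho position, the para position is blocked by the methoxy group, and C6' is deactivated by the aldehyde. The demand is mono-iodination at a hindered carbon without harm to the aldehyde.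

4 from 3. The C1'–CHO bond is cut; this carbon becomes C3 of ring C. Ortho-formylation of a phenol places it next to the 2'-oxygen. The forward step must choose the unhindered ortho carbon para to the benzyloxy group and not the carbon between the two oxygens.

3 from 1, through 2. The C2'–O bond is cut in the sense of a Baeyer–Villiger reaction; the formyl carbon of 1 is lost. Compound 1 already has the 4'- and 5'-oxygens differentiated as benzyl and methyl ethers. The demand is aryl migration, which the para methoxy group supports.

## Other disconnections considered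

Alternative 1: Ring B is cut at C1'–C6' and C3'–C4' and is built from the acyclic methyl ketone A1 and the acrylate A2. In the forward step the kinetic enolate of A1 adds to A2 in a Michael reaction. After proton transfer the other α-carbon attacks the ester in a Claisen closure, giving the racemic cyclohexane-1,3-dione enol A3.
- In favour: the alkyl chain on C3' between two oxygens and next to the methoxy-bearing carbon is fixed by connectivity alone. The chain arrives saturated with its tertiary oxygen in place. No transition metal or halogenation is needed. On regiochemical certainty at C3' this is the equal of the chosen plan, and on the state of the side chain it is better, since no alkyne is left to reduce at the end.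
- Against: A2 is a poor Michael acceptor because of its α-alkoxy group. A3 must be dehydrogenated to the arene, and loss of methanol from A3 leads without any oxidant to a resorcinol lacking the 5'-methoxy group, so aromatisation competes with the wanted oxidation.
- Comparison: after A3, C1' must still be functionalised and ring C built, for instance by the annulation used here. The alternative therefore solves ring B only and would be several steps longer than the chosen 11-step plan.

Alternative 2: Ring C is cut at O1–C8a and C4–C4a. Fluoride releases an aryne from A4. The enolate oxygen of the hydroxyacrylate A5 adds to the aryne carbon remote from the neighbouring benzyloxy group, and the resulting aryl anion, ortho to that group, attacks the ester to give A6.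
- In favour: like the chosen step it forms two bonds and one ring convergently, and ring B is again placed on C3 by the polarity of the two-carbon unit. A5 is a bench-stable enol, a point on which it is better than a moisture-sensitive enamine. The aryne regiochemistry is supported by the inductive effect of the adjacent alkoxy group.
- Against: A4 needs a multi-step preparation, against two steps for 16. The ambident enolate may arylate on carbon. The free tertiary hydroxyl of A5 can add to the aryne. A5 requires homologation of the same kind of benzaldehyde to an arylacetate plus a formylation. A6 carries benzyl and methoxymethyl groups, so hydrogenolysis and an acid step are both needed, the latter with the chromane risk.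
- Comparison: on bond count and mechanistic economy the two plans are equal. In the chosen plan the symmetry of 16 removes the regiochemical question that Alternative 2 answers only by electronic bias, and the overall route is shorter.

Alternative 3: Ring B is cut at C5'–C6', C1'–C2' and C2'–C3'. In a Dötz benzannulation the zerovalent chromium alkenyl(methoxy)carbene complex A7 takes up the ethynylchromone A8 and one CO ligand and gives the phenol A9.
- In favour: it forms three bonds, more than the chosen step, and sets every ring B substituent in one event on a preformed chromone; on bond count it is the better plan. A terminal alkyne places the chromonyl group next to the new hydroxyl and the hydrogen next to the carbene-derived methoxy carbon, as the target requires. The 2'-OH emerges free and distinct from the 4'-oxygen.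
- Against: the chromium reagent is stoichiometric, toxic and generates carbonyl waste. A7 needs an α-metalated enol ether and several steps. A8 is an ynone-like acceptor on a ring that nucleophiles can open. A9 is a para-methoxyphenol that can be oxidised to a quinone during oxidative removal of the metal. Benzyl, methoxymethyl and triethylsilyl groups remain, so an acid step is again needed.
- Comparison: counting the preparation of A7 and A8 and two or three deprotections, it is clearly longer than the chosen plan and worse on safety.

Key step: step 10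

Assumption: 3-(benzyloxy)-4-methoxybenzaldehyde (O-benzylisovanillin) is bought as such; it is one benzylation away from isovanillin. Compound 14 is dried from its hydrate before use.

Remark on the design: the connectivity of both annulation partners and of the annulation product was checked atom by atom against the target and needs no correction. The changes concern only protecting groups, the saturation level of the spectator side chain (all five carbons and the tertiary oxygen are in place), and the way the enamine is made.

## Route

Step 1
Reactants: 1 3-(benzyloxy)-4-methoxybenzaldehyde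
Product: 3 3-(benzyloxy)-4-methoxyphenol, via aryl formate 2 (not isolated)
Conditions: mCPBA, CH2Cl2, 0 °C to rt; NaHCO3 wash; then K2CO3 (cat.), MeOH, rt
Reagents that add atoms: 3-chloroperbenzoic acid, O=C(OO)c1cccc(Cl)c1
Why: Baeyer–Villiger (Dakin-type) oxidation; the electron-rich aryl group with its para methoxy substituent should migrate in the Criegee intermediate, and methanolysis of the formate frees the phenol that becomes the 2'-oxygen.

Step 2
Reactants: 3 3-(benzyloxy)-4-methoxyphenol
Product: 4 4-(benzyloxy)-2-hydroxy-5-methoxybenzaldehyde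
Conditions: MgCl2, Et3N, (CH2O)n, MeCN, reflux
Reagents that add atoms: formaldehyde (as paraformaldehyde), C=O
Why: Magnesium-phenoxide-directed ortho-formylation (Casnati–Skattebøl); of the two ortho carbons the unhindered one para to the benzyloxy group should react, not the carbon wedged between two oxygens. A second formaldehyde takes up hydride to give the aldehyde.

Step 3
Reactants: 4 4-(benzyloxy)-2-hydroxy-5-methoxybenzaldehyde
Product: 5 4-(benzyloxy)-2-hydroxy-3-iodo-5-methoxybenzaldehyde
Conditions: NIS, TFA (cat.), MeCN, 0 °C to rt, dark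
Reagents that add atoms: N-iodosuccinimide, O=C1CCC(=O)N1I
Why: Electrophilic aromatic iodination; C3 is the only free position ortho to the phenol and is also ortho to the benzyloxy group, the para position is blocked by OMe, and C6 is deactivated by the adjacent aldehyde.

Step 4
Reactants: 5 4-(benzyloxy)-2-hydroxy-3-iodo-5-methoxybenzaldehyde
Product: 6 2,4-bis(benzyloxy)-3-iodo-5-methoxybenzaldehyde
Conditions: BnBr, K2CO3, DMF, 50 °C
Reagents that add atoms: benzyl bromide, BrCc1ccccc1
Why: Williamson etherification of the acidic chelated phenol; capping it prevents benzofuran formation in the next step and makes both ring B phenols removable by hydrogenolysis.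

Step 5
Reactants: 6 2,4-bis(benzyloxy)-3-iodo-5-methoxybenzaldehyde; 7 2-methylbut-3-yn-2-ol
Product: 8 2,4-bis(benzyloxy)-3-(3-hydroxy-3-methylbut-1-yn-1-yl)-5-methoxybenzaldehyde
Conditions: PdCl2(PPh3)2 (cat.), CuI (cat.), Et3N, DMF, 60 °C, degassed
Reagents that add atoms: none
Why: Sonogashira coupling; aryl iodides flanked by two alkoxy groups couple with the slim alkyne partner on mild heating, and the aldehyde and free tertiary alcohol are tolerated.

Step 6
Reactants: 9 morpholine; 10 diphenylphosphine oxide
Product: 11 diphenyl(morpholin-4-ylmethyl)phosphine oxide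
Conditions: (CH2O)n, toluene, reflux, Dean–Stark
Reagents that add atoms: formaldehyde (as paraformaldehyde), C=O
Why: Phospha-Mannich (Kabachnik–Fields type) condensation; the iminium ion from 9 and formaldehyde is trapped by the P–H compound and water is removed.

Step 7
Reactants: 8 2,4-bis(benzyloxy)-3-(3-hydroxy-3-methylbut-1-yn-1-yl)-5-methoxybenzaldehyde; 11 diphenyl(morpholin-4-ylmethyl)phosphine oxide
Product: 13 4-[(E)-2-[2,4-bis(benzyloxy)-3-(3-hydroxy-3-methylbut-1-yn-1-yl)-5-methoxyphenyl]ethenyl]morpholine, via hydroxy phosphine oxide adduct 12 (not isolated)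
Conditions: 11 (2.3 equiv), n-BuLi, THF, −78 °C; add 8; then KOtBu, −78 °C to rt; cold aq. NaHCO3 work-up, dried over K2CO3, used crude
Reagents that add atoms: none
Why: Horner–Wittig olefination with an α-amino phosphine oxide carbanion; the potassium alkoxide of 12 should lose diphenylphosphinate by syn-elimination and give the β-morpholinostyrene directly, one extra equivalent of the anion being spent on the tertiary hydroxyl. The E isomer is expected to dominate, and any Z isomer is of no consequence because the alkene geometry is lost in step 10.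

Step 8
Reactants: 14 2,4,6-trihydroxybenzoic acid
Product: 15 tert-butyldimethylsilyl 2,4,6-tris(tert-butyldimethylsilyloxy)benzoate
Conditions: TBSCl (5 equiv), imidazole, DMAP (cat.), DMF, rt to 40 °C
Reagents that add atoms: tert-butyldimethylsilyl chloride, CC(C)(C)[Si](C)(C)Cl
Why: Exhaustive silylation; the silyl ester should form first and so remove the free acid that would decarboxylate, and excess reagent with mild warming should complete the two chelated ortho hydroxyls.

Step 9
Reactants: 15 tert-butyldimethylsilyl 2,4,6-tris(tert-butyldimethylsilyloxy)benzoate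
Product: 16 2,4,6-tris(tert-butyldimethylsilyloxy)benzoyl chloride
Conditions: (COCl)2, DMF (cat.), CH2Cl2, 0 °C to rt; volatiles removed with toluene, used crude
Reagents that add atoms: oxalyl chloride, O=C(Cl)C(=O)Cl
Why: Conversion of a silyl ester into the acid chloride by the chloroiminium salt from oxalyl chloride and DMF; the by-product is the silyl chloride and no HCl forms, so the aryl silyl ethers should persist.

Step 10
Reactants: 13 4-[(E)-2-[2,4-bis(benzyloxy)-3-(3-hydroxy-3-methylbut-1-yn-1-yl)-5-methoxyphenyl]ethenyl]morpholine; 16 2,4,6-tris(tert-butyldimethylsilyloxy)benzoyl chloride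
Product: 19 3-[2,4-bis(benzyloxy)-3-(3-hydroxy-3-methylbut-1-yn-1-yl)-5-methoxyphenyl]-5,7-dihydroxy-4H-chromen-4-one, via silylated enaminone 17 (not isolated), via triphenol enaminone 18 (not isolated)
Conditions: Et3N, CH2Cl2, 0 °C to rt; then K2CO3, MeOH, rt; then AcOH to pH 5, rt
Reagents that add atoms: none
Why: This is the known chromone annulation of an O-silyl salicyloyl chloride with an enamine, applied to a symmetrical tris-silyl partner. The aryl-bearing β-carbon of 13, activated by the morpholine lone pair, attacks the acyl carbon of 16, whose electron-rich ring should let it react through an acylium-like, sterically undemanding transition state; Et3N takes HCl from the iminium ion and the α-aryl enaminone 17 results (bond C3–C4). Any N-acylation gives an acylammonium ion that is itself an acyl donor and should drain into the conjugation-stabilised C-acyl product, and the hindered tertiary propargylic alcohol cannot compete with the enamine carbon. K2CO3 in MeOH then cleaves the three aryl silyl ethers to 18, an ortho phenoxide adds to the aminomethylene carbon in a 6-endo-trig conjugate addition (bond O1–C2), and morpholine leaves by E1cB elimination, which the final AcOH treatment completes by protonating the nitrogen; ring C thus closes as the 4-pyranone. The two ortho oxygens of 16 are equivalent, so no regiochemical choice arises; the unused one becomes the chelated 5-OH and the para oxygen the 7-OH. The step needs ring B on C3 and not on C2, and the enamine polarity secures this: the aryl-bearing carbon is the nucleophile and the nitrogen-bearing carbon the later electrophile. No stereocentre is formed, and the alkene geometry of 13 and 17 disappears on cyclisation.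

Step 11
Reactants: 19 3-[2,4-bis(benzyloxy)-3-(3-hydroxy-3-methylbut-1-yn-1-yl)-5-methoxyphenyl]-5,7-dihydroxy-4H-chromen-4-one
Product: 20 3-[2,4-dihydroxy-3-(3-hydroxy-3-methylbutyl)-5-methoxyphenyl]-5,7-dihydroxy-4H-chromen-4-one
Conditions: H2 (1 atm), Pd/C, EtOAc–MeOH, rt, stopped at full conversion
Reagents that add atoms: none
Why: Heterogeneous hydrogenation; the aryl alkyne should be saturated first and the two aryl benzyl ethers cleaved by hydrogenolysis in a neutral medium, so the tertiary alcohol never meets acid. The vinylogous ester C2=C3 of ring C is reduced much more slowly and should survive if the reaction is stopped in time.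

## Compound list

1 | 3-(benzyloxy)-4-methoxybenzaldehyde | COc1ccc(C=O)cc1OCc1ccccc1 | starting material
2 | 3-(benzyloxy)-4-methoxyphenyl formate | COc1ccc(OC=O)cc1OCc1ccccc1 | intermediate
3 | 3-(benzyloxy)-4-methoxyphenol | COc1ccc(O)cc1OCc1ccccc1 | intermediate
4 | 4-(benzyloxy)-2-hydroxy-5-methoxybenzaldehyde | COc1cc(C=O)c(O)cc1OCc1ccccc1 | intermediate
5 | 4-(benzyloxy)-2-hydroxy-3-iodo-5-methoxybenzaldehyde | COc1cc(C=O)c(O)c(I)c1OCc1ccccc1 | intermediate
6 | 2,4-bis(benzyloxy)-3-iodo-5-methoxybenzaldehyde | COc1cc(C=O)c(OCc2ccccc2)c(I)c1OCc1ccccc1 | intermediate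
7 | 2-methylbut-3-yn-2-ol | C#CC(C)(C)O | starting material
8 | 2,4-bis(benzyloxy)-3-(3-hydroxy-3-methylbut-1-yn-1-yl)-5-methoxybenzaldehyde | COc1cc(C=O)c(OCc2ccccc2)c(C#CC(C)(C)O)c1OCc1ccccc1 | intermediate
9 | morpholine | C1COCCN1 | starting material
10 | diphenylphosphine oxide | O=[PH](c1ccccc1)c1ccccc1 | starting material
11 | diphenyl(morpholin-4-ylmethyl)phosphine oxide | O=P(CN1CCOCC1)(c1ccccc1)c1ccccc1 | intermediate
12 | 1-[2,4-bis(benzyloxy)-3-(3-hydroxy-3-methylbut-1-yn-1-yl)-5-methoxyphenyl]-2-(diphenylphosphoryl)-2-(morpholin-4-yl)ethan-1-ol (mixture of diastereomers, present as its alkoxide) | COc1cc(C(O)C(N2CCOCC2)P(=O)(c2ccccc2)c2ccccc2)c(OCc2ccccc2)c(C#CC(C)(C)O)c1OCc1ccccc1 | intermediate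
13 | 4-[(E)-2-[2,4-bis(benzyloxy)-3-(3-hydroxy-3-methylbut-1-yn-1-yl)-5-methoxyphenyl]ethenyl]morpholine | COc1cc(/C=C/N2CCOCC2)c(OCc2ccccc2)c(C#CC(C)(C)O)c1OCc1ccccc1 | intermediate
14 | 2,4,6-trihydroxybenzoic acid | O=C(O)c1c(O)cc(O)cc1O | starting material
15 | tert-butyldimethylsilyl 2,4,6-tris(tert-butyldimethylsilyloxy)benzoate | CC(C)(C)[Si](C)(C)OC(=O)c1c(O[Si](C)(C)C(C)(C)C)cc(O[Si](C)(C)C(C)(C)C)cc1O[Si](C)(C)C(C)(C)C | intermediate
16 | 2,4,6-tris(tert-butyldimethylsilyloxy)benzoyl chloride | O=C(Cl)c1c(O[Si](C)(C)C(C)(C)C)cc(O[Si](C)(C)C(C)(C)C)cc1O[Si](C)(C)C(C)(C)C | intermediate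
17 | 2-[2,4-bis(benzyloxy)-3-(3-hydroxy-3-methylbut-1-yn-1-yl)-5-methoxyphenyl]-3-(morpholin-4-yl)-1-[2,4,6-tris(tert-butyldimethylsilyloxy)phenyl]prop-2-en-1-one (alkene geometry not fixed) | COc1cc(C(=CN2CCOCC2)C(=O)c2c(O[Si](C)(C)C(C)(C)C)cc(O[Si](C)(C)C(C)(C)C)cc2O[Si](C)(C)C(C)(C)C)c(OCc2ccccc2)c(C#CC(C)(C)O)c1OCc1ccccc1 | intermediate
18 | 2-[2,4-bis(benzyloxy)-3-(3-hydroxy-3-methylbut-1-yn-1-yl)-5-methoxyphenyl]-3-(morpholin-4-yl)-1-(2,4,6-trihydroxyphenyl)prop-2-en-1-one (alkene geometry not fixed) | COc1cc(C(=CN2CCOCC2)C(=O)c2c(O)cc(O)cc2O)c(OCc2ccccc2)c(C#CC(C)(C)O)c1OCc1ccccc1 | intermediate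
19 | 3-[2,4-bis(benzyloxy)-3-(3-hydroxy-3-methylbut-1-yn-1-yl)-5-methoxyphenyl]-5,7-dihydroxy-4H-chromen-4-one | COc1cc(-c2coc3cc(O)cc(O)c3c2=O)c(OCc2ccccc2)c(C#CC(C)(C)O)c1OCc1ccccc1 | intermediate
20 | 3-[2,4-dihydroxy-3-(3-hydroxy-3-methylbutyl)-5-methoxyphenyl]-5,7-dihydroxy-4H-chromen-4-one (achiral) | COc1cc(-c2coc3cc(O)cc(O)c3c2=O)c(O)c(CCC(C)(C)O)c1O | target

## Step count and least certain steps

Total step count: 11. Longest linear sequence: 8 steps (steps 1, 2, 3, 4, 5, 7, 10 and 11).

Step 10 (key step). The most likely failure is slow or incomplete C-acylation, because the acyl carbon of 16 lies between two silyloxy groups and the nucleophilic carbon of 13 carries an ortho-substituted aryl group. Hydrolysis of the enamine by adventitious water, or early loss of an ortho silyl group from 16, would add to it. The fallback builds ring C by a different, known sequence and sets out from 8: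
- Claisen–Schmidt condensation of 8 with 1-[2,4-bis(benzyloxy)-6-hydroxyphenyl]ethan-1-one F1 (KOH, EtOH, rt) should give the chalcone F2.
- Oxidative 1,2-shift of ring B with PhI(OAc)2 and TsOH in MeOH–HC(OMe)3, the trivalent iodine counterpart of the thallium-mediated chalcone rearrangement, should give the β-keto acetal F3.
- Dilute HCl in MeOH should close ring C to the tetrabenzyl isoflavone F4.
- H2 over Pd/C then cleaves four benzyl ethers and saturates the alkyne, and the route is rejoined at 20.

Step 8. The most likely failure is incomplete silylation of the second chelated ortho hydroxyl, or decarboxylation of 14 before the silyl ester has formed. The fallback sets out from 14 and uses a differentiated ring A partner: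
- Acetone with TFAA/TFA should give the acetonide 5,7-dihydroxy-2,2-dimethyl-4H-1,3-benzodioxin-4-one F5.
- BnBr/K2CO3 gives the bis(benzyl) ether F6.
- KOH in aqueous THF opens it to 2,4-bis(benzyloxy)-6-hydroxybenzoic acid F7.
- TBSCl/imidazole gives the silyl ether silyl ester F8.
- (COCl)2 with catalytic DMF gives 4,6-bis(benzyloxy)-2-(tert-butyldimethylsilyloxy)benzoyl chloride F9.
- F9 and 13 under the conditions of step 10 should pass through the silylated enaminone F10 and the phenol enaminone F11 to F4, which H2 over Pd/C converts into 20.

Step 7. The most likely failures are incomplete elimination of adduct 12 with reversion to 8, hydrolysis of the enamine during isolation, and base-induced loss of acetone from the propargylic alkoxide. The fallback is the classical homologation, setting out from 8: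
- Wittig reaction with the ylide from (methoxymethyl)triphenylphosphonium chloride and KOtBu should give the enol ether 4-[2,6-bis(benzyloxy)-3-methoxy-5-(2-methoxyethenyl)phenyl]-2-methylbut-3-yn-2-ol F12.
- Aqueous formic acid hydrolyses it to the arylacetaldehyde F13.
- Condensation of F13 with 9 in toluene over 4 Å molecular sieves returns to the route at 13.

Step 11. The most likely failure is over-reduction, either saturation of C2=C3 of ring C or hydrogenolysis of the propargylic C–O bond, because three tasks lengthen the exposure to hydrogen. The fallback divides the work and sets out from 8: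
- H2 over Pd/C poisoned with Ph2S should saturate the alkyne only and give 2,4-bis(benzyloxy)-3-(3-hydroxy-3-methylbutyl)-5-methoxybenzaldehyde F14.
- The conditions of step 7 should lead through the adduct F15 to the saturated enamine F16.
- F16 with 16 under the conditions of step 10 should pass through the silylated enaminone F17 and the triphenol enaminone F18 to the saturated bis(benzyl) isoflavone F19.
- A short hydrogenolysis of F19 over Pd/C, which now has only two aryl benzyl ethers to cleave, returns to the route at 20.

## Further compounds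

F1 | step 10 | 1-[2,4-bis(benzyloxy)-6-hydroxyphenyl]ethan-1-one | CC(=O)c1c(O)cc(OCc2ccccc2)cc1OCc1ccccc1
F2 | step 10 | (E)-1-[2,4-bis(benzyloxy)-6-hydroxyphenyl]-3-[2,4-bis(benzyloxy)-3-(3-hydroxy-3-methylbut-1-yn-1-yl)-5-methoxyphenyl]prop-2-en-1-one | COc1cc(/C=C/C(=O)c2c(O)cc(OCc3ccccc3)cc2OCc2ccccc2)c(OCc2ccccc2)c(C#CC(C)(C)O)c1OCc1ccccc1
F3 | step 10 | racemic 1-[2,4-bis(benzyloxy)-6-hydroxyphenyl]-2-[2,4-bis(benzyloxy)-3-(3-hydroxy-3-methylbut-1-yn-1-yl)-5-methoxyphenyl]-3,3-dimethoxypropan-1-one | COc1cc(C(C(OC)OC)C(=O)c2c(O)cc(OCc3ccccc3)cc2OCc2ccccc2)c(OCc2ccccc2)c(C#CC(C)(C)O)c1OCc1ccccc1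
F4 | step 10 | 5,7-bis(benzyloxy)-3-[2,4-bis(benzyloxy)-3-(3-hydroxy-3-methylbut-1-yn-1-yl)-5-methoxyphenyl]-4H-chromen-4-one | COc1cc(-c2coc3cc(OCc4ccccc4)cc(OCc4ccccc4)c3c2=O)c(OCc2ccccc2)c(C#CC(C)(C)O)c1OCc1ccccc1
F5 | step 8 | 5,7-dihydroxy-2,2-dimethyl-4H-1,3-benzodioxin-4-one | CC1(C)OC(=O)c2c(O)cc(O)cc2O1
F6 | step 8 | 5,7-bis(benzyloxy)-2,2-dimethyl-4H-1,3-benzodioxin-4-one | CC1(C)OC(=O)c2c(OCc3ccccc3)cc(OCc3ccccc3)cc2O1
F7 | step 8 | 2,4-bis(benzyloxy)-6-hydroxybenzoic acid | O=C(O)c1c(O)cc(OCc2ccccc2)cc1OCc1ccccc1
F8 | step 8 | tert-butyldimethylsilyl 2,4-bis(benzyloxy)-6-(tert-butyldimethylsilyloxy)benzoate | CC(C)(C)[Si](C)(C)OC(=O)c1c(O[Si](C)(C)C(C)(C)C)cc(OCc2ccccc2)cc1OCc1ccccc1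
F9 | step 8 | 4,6-bis(benzyloxy)-2-(tert-butyldimethylsilyloxy)benzoyl chloride | O=C(Cl)c1c(O[Si](C)(C)C(C)(C)C)cc(OCc2ccccc2)cc1OCc1ccccc1
F10 | step 8 | 1-[2,4-bis(benzyloxy)-6-(tert-butyldimethylsilyloxy)phenyl]-2-[2,4-bis(benzyloxy)-3-(3-hydroxy-3-methylbut-1-yn-1-yl)-5-methoxyphenyl]-3-(morpholin-4-yl)prop-2-en-1-one | COc1cc(C(=CN2CCOCC2)C(=O)c2c(O[Si](C)(C)C(C)(C)C)cc(OCc3ccccc3)cc2OCc2ccccc2)c(OCc2ccccc2)c(C#CC(C)(C)O)c1OCc1ccccc1
F11 | step 8 | 1-[2,4-bis(benzyloxy)-6-hydroxyphenyl]-2-[2,4-bis(benzyloxy)-3-(3-hydroxy-3-methylbut-1-yn-1-yl)-5-methoxyphenyl]-3-(morpholin-4-yl)prop-2-en-1-one | COc1cc(C(=CN2CCOCC2)C(=O)c2c(O)cc(OCc3ccccc3)cc2OCc2ccccc2)c(OCc2ccccc2)c(C#CC(C)(C)O)c1OCc1ccccc1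
F12 | step 7 | 4-[2,6-bis(benzyloxy)-3-methoxy-5-(2-methoxyethenyl)phenyl]-2-methylbut-3-yn-2-ol (E/Z mixture) | COC=Cc1cc(OC)c(OCc2ccccc2)c(C#CC(C)(C)O)c1OCc1ccccc1
F13 | step 7 | 2-[2,4-bis(benzyloxy)-3-(3-hydroxy-3-methylbut-1-yn-1-yl)-5-methoxyphenyl]acetaldehyde | O=CCc1cc(OC)c(OCc2ccccc2)c(C#CC(C)(C)O)c1OCc1ccccc1
F14 | step 11 | 2,4-bis(benzyloxy)-3-(3-hydroxy-3-methylbutyl)-5-methoxybenzaldehyde | COc1cc(C=O)c(OCc2ccccc2)c(CCC(C)(C)O)c1OCc1ccccc1
F15 | step 11 | 1-[2,4-bis(benzyloxy)-3-(3-hydroxy-3-methylbutyl)-5-methoxyphenyl]-2-(diphenylphosphoryl)-2-(morpholin-4-yl)ethan-1-ol (mixture of diastereomers) | COc1cc(C(O)C(N2CCOCC2)P(=O)(c2ccccc2)c2ccccc2)c(OCc2ccccc2)c(CCC(C)(C)O)c1OCc1ccccc1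
F16 | step 11 | 4-[(E)-2-[2,4-bis(benzyloxy)-3-(3-hydroxy-3-methylbutyl)-5-methoxyphenyl]ethenyl]morpholine | COc1cc(/C=C/N2CCOCC2)c(OCc2ccccc2)c(CCC(C)(C)O)c1OCc1ccccc1
F17 | step 11 | 2-[2,4-bis(benzyloxy)-3-(3-hydroxy-3-methylbutyl)-5-methoxyphenyl]-3-(morpholin-4-yl)-1-[2,4,6-tris(tert-butyldimethylsilyloxy)phenyl]prop-2-en-1-one | COc1cc(C(=CN2CCOCC2)C(=O)c2c(O[Si](C)(C)C(C)(C)C)cc(O[Si](C)(C)C(C)(C)C)cc2O[Si](C)(C)C(C)(C)C)c(OCc2ccccc2)c(CCC(C)(C)O)c1OCc1ccccc1
F18 | step 11 | 2-[2,4-bis(benzyloxy)-3-(3-hydroxy-3-methylbutyl)-5-methoxyphenyl]-3-(morpholin-4-yl)-1-(2,4,6-trihydroxyphenyl)prop-2-en-1-one | COc1cc(C(=CN2CCOCC2)C(=O)c2c(O)cc(O)cc2O)c(OCc2ccccc2)c(CCC(C)(C)O)c1OCc1ccccc1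
F19 | step 11 | 3-[2,4-bis(benzyloxy)-3-(3-hydroxy-3-methylbutyl)-5-methoxyphenyl]-5,7-dihydroxy-4H-chromen-4-one | COc1cc(-c2coc3cc(O)cc(O)c3c2=O)c(OCc2ccccc2)c(CCC(C)(C)O)c1OCc1ccccc1
A1 | alternative 1 | 6-methyl-6-(triethylsilyloxy)heptan-2-one | CC(=O)CCCC(C)(C)O[Si](CC)(CC)CC
A2 | alternative 1 | methyl 2-methoxyprop-2-enoate | C=C(OC)C(=O)OC
A3 | alternative 1 | racemic 3-hydroxy-4-methoxy-2-[3-methyl-3-(triethylsilyloxy)butyl]cyclohex-2-en-1-one | COC1CCC(=O)C(CCC(C)(C)O[Si](CC)(CC)CC)=C1O
A4 | alternative 2 | 3,5-bis(benzyloxy)-2-(trimethylsilyl)phenyl trifluoromethanesulfonate | C[Si](C)(C)c1c(OCc2ccccc2)cc(OCc2ccccc2)cc1OS(=O)(=O)C(F)(F)F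
A5 | alternative 2 | methyl 3-hydroxy-2-[3-(3-hydroxy-3-methylbutyl)-5-methoxy-2,4-bis(methoxymethoxy)phenyl]prop-2-enoate | COC(=O)C(=CO)c1cc(OC)c(OCOC)c(CCC(C)(C)O)c1OCOC
A6 | alternative 2 | 5,7-bis(benzyloxy)-3-[3-(3-hydroxy-3-methylbutyl)-5-methoxy-2,4-bis(methoxymethoxy)phenyl]-4H-chromen-4-one | COc1cc(-c2coc3cc(OCc4ccccc4)cc(OCc4ccccc4)c3c2=O)c(OCOC)c(CCC(C)(C)O)c1OCOC
A7 | alternative 3 | pentacarbonyl{methoxy[1-(methoxymethoxy)-5-methyl-5-(triethylsilyloxy)hex-1-en-1-yl]methylidene}chromium | COC(C(OCOC)=CCCC(C)(C)O[Si](CC)(CC)CC)=[Cr](=C=O)(=C=O)(=C=O)(=C=O)=C=O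
A8 | alternative 3 | 5,7-bis(benzyloxy)-3-ethynyl-4H-chromen-4-one | C#Cc1coc2cc(OCc3ccccc3)cc(OCc3ccccc3)c2c1=O
A9 | alternative 3 | 5,7-bis(benzyloxy)-3-[2-hydroxy-5-methoxy-4-(methoxymethoxy)-3-(3-methyl-3-(triethylsilyloxy)butyl)phenyl]-4H-chromen-4-one | COc1cc(-c2coc3cc(OCc4ccccc4)cc(OCc4ccccc4)c3c2=O)c(O)c(CCC(C)(C)O[Si](CC)(CC)CC)c1OCOC
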